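The route cuts the O1–C6 bond of the 1,2-dioxane ring, the peroxide link to the fully substituted carbon that carries the methyl and hexadecyl groups. In one acid-catalysed operation the hydroperoxide on C3 opens a trans C6–C7 epoxide at its tertiary carbon with inversion; this closes the six-membered peroxide ring in the 6-exo mode and fixes C6. The cyclisation substrate is an open-chain α-methoxy hydroperoxide at C3 beside a PMB-protected quaternary C4 and the (6R,7R)-epoxide, assembled by Ireland–Claisen rearrangement, Shi epoxidation and enol ether ozonolysis. The C7 hydroxyl is then removed and the γ-lactone ring (C1–C4) is closed last from the C4 oxygen.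

Key step: step 11

Atom labels used below: C1 lactone C=O, C2 lactone CH2, C3 the CH on peroxide oxygen O2, C4 the quaternary carbon on the lactone ring oxygen, C5 the dioxane CH2, C6 the quaternary carbon on peroxide oxygen O1, C7 the first chain carbon. PMB = 4-methoxybenzyl.

Assumption: the lactate stereocentre is destroyed on enolisation in step 5, so racemic ethyl lactate is used and 6–8 are mixtures at that carbon. C3 in 17–24 is a mixture of epimers that converge in step 16.

Step 1
Reactants: 1 hexadecanal; 2 isopropenylmagnesium bromide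
Product: 3 rac-2-methyloctadec-1-en-3-ol
Conditions: THF, 0 °C; aq. NH4Cl
Reagents that add atoms: none
Why: Grignard addition to the aldehyde gives the secondary allylic alcohol, whose carbinol carbon becomes C7 and whose isopropenyl group supplies C6, its methyl and C5.

Step 2
Reactants: 3 rac-2-methyloctadec-1-en-3-ol
Product: 4 (3S)-2-methyloctadec-1-en-3-ol
Conditions: Ti(Oi-Pr)4 (0.1 equiv), D-(−)-diisopropyl tartrate (0.15 equiv), t-BuOOH (0.6 equiv), 4 Å MS, CH2Cl2, −20 °C
Reagents that add atoms: none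
Why: Sharpless kinetic resolution: with the D-tartrate the (3R)-alcohol should be epoxidised much faster, so the (3S)-alcohol is recovered enantioenriched when the reaction is run slightly past half conversion.

Step 3
Reactants: 5 ethyl lactate (racemic)
Product: 7 2-[(4-methoxybenzyl)oxy]propanoic acid, via ethyl O-PMB-lactate 6 (not isolated)
Conditions: NaH, 4-MeOC6H4CH2Cl, Bu4NI (cat.), THF/DMF, 0 °C → rt; then LiOH, H2O/MeOH, rt; HCl to pH 2
Reagents that add atoms: 4-methoxybenzyl chloride, COc1ccc(CCl)cc1; lithium hydroxide, [Li+].[OH-]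
Why: Williamson etherification of the lactate alkoxide followed by saponification in the same flask; racemisation does not matter because this centre is erased in step 5.

Step 4
Reactants: 4 (3S)-2-methyloctadec-1-en-3-ol; 7 2-[(4-methoxybenzyl)oxy]propanoic acid
Product: 8 (3S)-2-methyloctadec-1-en-3-yl 2-[(4-methoxybenzyl)oxy]propanoate
Conditions: DCC, DMAP (cat.), CH2Cl2, 0 °C → rt
Reagents that add atoms: none
Why: Steglich esterification acylates the allylic hydroxyl on oxygen, so the carbinol configuration is retained.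

Step 5
Reactants: 8 (3S)-2-methyloctadec-1-en-3-yl 2-[(4-methoxybenzyl)oxy]propanoate
Product: 11 (2S,4E)-2-[(4-methoxybenzyl)oxy]-2,4-dimethylicos-4-enoic acid, via silyl ketene acetal 9 (not isolated), via trimethylsilyl ester 10 (not isolated)
Conditions: LiN(i-Pr)2, THF, −78 °C; Me3SiCl/Et3N, −78 °C → rt; 1 M HCl
Reagents that add atoms: none
Why: Ireland–Claisen rearrangement: lithium chelation by the PMB ether oxygen should give the (Z)-ketene acetal, and the chair transition state with the pentadecyl group equatorial relays the (S)-carbinol centre to (S)-C4 while forming the C4–C5 bond and the E C6=C7 alkene.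

Step 6
Reactants: 11 (2S,4E)-2-[(4-methoxybenzyl)oxy]-2,4-dimethylicos-4-enoic acid
Product: 12 methyl (2S,4E)-2-[(4-methoxybenzyl)oxy]-2,4-dimethylicos-4-enoate
Conditions: MeI, K2CO3, DMF, rt
Reagents that add atoms: iodomethane, CI
Why: SN2 O-methylation of the carboxylate; an ester at C3, unlike a free acid or a C3 alcohol, cannot open the epoxide made in the next step by 5-exo attack at C6.

Step 7
Reactants: 12 methyl (2S,4E)-2-[(4-methoxybenzyl)oxy]-2,4-dimethylicos-4-enoate
Product: 13 methyl (2S)-2-[(4-methoxybenzyl)oxy]-2-methyl-3-[(2R,3R)-2-methyl-3-pentadecyloxiran-2-yl]propanoate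
Conditions: D-fructose-derived ketone catalyst (1,2:4,5-di-O-isopropylidene-β-D-erythro-2,3-hexodiulo-2,6-pyranose, 0.3 equiv), KHSO5 (as 2KHSO5·KHSO4·K2SO4), K2CO3, Bu4NHSO4, MeCN/CH2(OMe)2/aq. Na2B4O7 buffer, 0 °C
Reagents that add atoms: potassium peroxymonosulfate, [K+].[O-]S(=O)(=O)OO
Why: Shi epoxidation: the chiral dioxirane transfers oxygen to the E-trisubstituted alkene through the spiro transition state, and the D-fructose-derived catalyst should give the (6R,7R)-epoxide under reagent control, the C4 centre being too remote to interfere.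

Step 8
Reactants: 13 methyl (2S)-2-[(4-methoxybenzyl)oxy]-2-methyl-3-[(2R,3R)-2-methyl-3-pentadecyloxiran-2-yl]propanoate
Product: 14 (2S)-2-[(4-methoxybenzyl)oxy]-2-methyl-3-[(2R,3R)-2-methyl-3-pentadecyloxiran-2-yl]propanal
Conditions: i-Bu2AlH (1.1 equiv), CH2Cl2, −78 °C; MeOH, aq. KNaC4H4O6
Reagents that add atoms: none
Why: Partial reduction of the α-alkoxy ester should stop at the chelated aluminium hemiacetal at −78 °C, which releases the non-enolisable aldehyde on work-up; the epoxide is not attacked at this temperature.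

Step 9
Reactants: 14 (2S)-2-[(4-methoxybenzyl)oxy]-2-methyl-3-[(2R,3R)-2-methyl-3-pentadecyloxiran-2-yl]propanal; 15 (methoxymethyl)triphenylphosphonium chloride
Product: 16 (2R,3R)-2-[(2S)-4-methoxy-2-[(4-methoxybenzyl)oxy]-2-methylbut-3-en-1-yl]-2-methyl-3-pentadecyloxirane (E/Z mixture)
Conditions: KN(SiMe3)2, THF, 0 °C → rt
Reagents that add atoms: none
Why: Wittig methoxymethylenation of the hindered, non-enolisable aldehyde gives the enol ether; both alkene isomers serve equally in the next step.

Step 10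
Reactants: 16 (2R,3R)-2-[(2S)-4-methoxy-2-[(4-methoxybenzyl)oxy]-2-methylbut-3-en-1-yl]-2-methyl-3-pentadecyloxirane
Product: 17 (2S)-1-hydroperoxy-1-methoxy-2-[(4-methoxybenzyl)oxy]-2-methyl-3-[(2R,3R)-2-methyl-3-pentadecyloxiran-2-yl]propane (both C3 epimers)
Conditions: O3 (1 equiv), CH2Cl2/MeOH 4:1, NaHCO3, −78 °C; N2 purge; concentrate below 20 °C
Reagents that add atoms: ozone, [O-][O+]=O; methanol, CO
Why: Ozonolysis of the enol ether: the primary ozonide fragments to methyl formate and the carbonyl oxide on C3, which methanol traps as the α-methoxy hydroperoxide; the electron-rich enol ether should consume the ozone before the anisyl ring does, and the epoxide is inert.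

Step 11
Reactants: 17 (2S)-1-hydroperoxy-1-methoxy-2-[(4-methoxybenzyl)oxy]-2-methyl-3-[(2R,3R)-2-methyl-3-pentadecyloxiran-2-yl]propane
Product: 18 (1R)-1-[(3S,5S,6RS)-6-methoxy-5-[(4-methoxybenzyl)oxy]-3,5-dimethyl-1,2-dioxan-3-yl]hexadecan-1-ol
Conditions: (+)-camphor-10-sulfonic acid (10 mol%), CH2Cl2, 0 °C → rt; solid NaHCO3
Reagents that add atoms: none
Why: Protonation of the epoxide oxygen makes C6 electrophilic, and the terminal oxygen of the C3 hydroperoxide attacks it from the side opposite the breaking C6–O bond, forming O1–C6 and leaving the epoxide oxygen as the C7 hydroxyl. The closest known reaction type is the acid-catalysed intramolecular opening of epoxides and oxetanes by hydroperoxides and hydroperoxy acetals to give 1,2-dioxanes and 1,2-dioxolanes. The 1,2-dioxane closes in the 6-exo-tet mode, assisted by the gem-disubstituted C4. C6 is set by stereospecific inversion of the (6R) epoxide carbon and is therefore controlled by the catalyst of step 7, while C4 and C7 are untouched and both C3 epimers cyclise. The step needs attack at C6 and not C7, and by the hydroperoxide and not another oxygen: C6 is the tertiary, cation-stabilising terminus and gives a six- rather than a seven-membered ring, the PMB ether oxygen could only form a four-membered ring at C6, the methoxy oxygen would have to form an oxonium ion, and C3 carries no free hydroxyl.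

Step 12
Reactants: 18 (1R)-1-[(3S,5S,6RS)-6-methoxy-5-[(4-methoxybenzyl)oxy]-3,5-dimethyl-1,2-dioxan-3-yl]hexadecan-1-ol
Product: 19 O-{(1R)-1-[(3S,5S,6RS)-6-methoxy-5-[(4-methoxybenzyl)oxy]-3,5-dimethyl-1,2-dioxan-3-yl]hexadecyl} O-phenyl carbonothioate
Conditions: PhOC(S)Cl, pyridine, DMAP, CH2Cl2, 0 °C → rt
Reagents that add atoms: O-phenyl chlorothionoformate, S=C(Cl)Oc1ccccc1
Why: DMAP-catalysed acylation of the secondary C7 hydroxyl gives the thionocarbonate without the alkoxide conditions of xanthate formation, under which a β-peroxy alkoxide could fragment.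

Step 13
Reactants: 19 O-{(1R)-1-[(3S,5S,6RS)-6-methoxy-5-[(4-methoxybenzyl)oxy]-3,5-dimethyl-1,2-dioxan-3-yl]hexadecyl} O-phenyl carbonothioate
Product: 20 (3R,5S,6RS)-3-hexadecyl-6-methoxy-5-[(4-methoxybenzyl)oxy]-3,5-dimethyl-1,2-dioxane
Conditions: Bu3SnH (5 equiv, 0.5 M), Et3B, air (trace), toluene, 0 °C → rt
Reagents that add atoms: none
Why: Barton–McCombie deoxygenation: the secondary C7 radical should be reduced by the concentrated stannane faster than it can displace on O1 to give an epoxide, the low initiation temperature favouring hydrogen transfer, and C6 is not touched.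

Step 14
Reactants: 20 (3R,5S,6RS)-3-hexadecyl-6-methoxy-5-[(4-methoxybenzyl)oxy]-3,5-dimethyl-1,2-dioxane
Product: 21 (4S,6R)-6-hexadecyl-3-methoxy-4,6-dimethyl-1,2-dioxan-4-ol
Conditions: DDQ, CH2Cl2/pH 7 phosphate buffer, 0 °C → rt
Reagents that add atoms: none
Why: Oxidative cleavage of the PMB ether by benzylic hydride abstraction and hydrolysis frees the tertiary C4 hydroxyl; the peroxide and the peroxyacetal are inert to the quinone.

Step 15
Reactants: 21 (4S,6R)-6-hexadecyl-3-methoxy-4,6-dimethyl-1,2-dioxan-4-ol; 22 acetic anhydride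
Product: 23 (4S,6R)-6-hexadecyl-3-methoxy-4,6-dimethyl-1,2-dioxan-4-yl acetate
Conditions: DMAP, pyridine, CH2Cl2, rt → 40 °C
Reagents that add atoms: none
Why: DMAP-catalysed acetylation of the tertiary alcohol places C1 and C2 on the C4 oxygen under weakly basic conditions that should not trigger Kornblum–DeLaMare cleavage at C3.

Step 16
Reactants: 23 (4S,6R)-6-hexadecyl-3-methoxy-4,6-dimethyl-1,2-dioxan-4-yl acetate
Product: 25 (3R,4aS,7aS)-3-hexadecyl-3,4a-dimethyl-4,4a,7,7a-tetrahydro-3H-furo[3,2-c][1,2]dioxin-6-one (target), via silyl ketene acetal 24 (not isolated)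
Conditions: LiN(i-Pr)2, Me3SiCl (in situ quench), THF, −78 °C; evaporate, pentane, filter; then Me3SiOTf (20 mol%), CH2Cl2, −78 → −40 °C
Reagents that add atoms: none
Why: Proposed new method: Me3SiOTf should ionise the C3 methoxy group to the cyclic peroxycarbenium ion, which the ketene acetal carbon C2, tethered through the C4 oxygen, can reach only on the face syn to the C4–O bond, so C2–C3 bond formation gives the cis-fused (3S) junction and the silyloxycarbenium ion collapses to the γ-lactone with loss of Me3SiOMe; the closest known reaction type is the Lewis acid-mediated intermolecular addition of silyl ketene acetals to peroxycarbenium ions from 3-alkoxy-1,2-dioxolanes and open-chain monoperoxyacetals (Mukaiyama-type), and the 5-(enolendo)-exo-trig closure has its analogy in Dieckmann-type cyclisations of α-acyloxy esters to tetronic acids.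

Compound list
1 | hexadecanal | CCCCCCCCCCCCCCCC=O | starting material
2 | isopropenylmagnesium bromide | CC(=C)[Mg]Br | starting material
3 | rac-2-methyloctadec-1-en-3-ol | CCCCCCCCCCCCCCCC(O)C(C)=C | intermediate
4 | (3S)-2-methyloctadec-1-en-3-ol | CCCCCCCCCCCCCCC[C@H](O)C(C)=C | intermediate
5 | ethyl lactate (racemic) | CC(O)C(=O)OCC | starting material
6 | ethyl 2-[(4-methoxybenzyl)oxy]propanoate (racemic) | CCOC(=O)C(C)OCc1ccc(OC)cc1 | intermediate
7 | 2-[(4-methoxybenzyl)oxy]propanoic acid (racemic) | CC(OCc1ccc(OC)cc1)C(O)=O | intermediate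
8 | (3S)-2-methyloctadec-1-en-3-yl 2-[(4-methoxybenzyl)oxy]propanoate (both epimers at the propanoate carbon) | CCCCCCCCCCCCCCC[C@H](OC(=O)C(C)OCc1ccc(OC)cc1)C(C)=C | intermediate
9 | trimethyl{[(1Z)-2-[(4-methoxybenzyl)oxy]-1-{[(3S)-2-methyloctadec-1-en-3-yl]oxy}prop-1-en-1-yl]oxy}silane | CCCCCCCCCCCCCCC[C@H](O/C(O[Si](C)(C)C)=C(\C)OCc1ccc(OC)cc1)C(C)=C | intermediate
10 | trimethylsilyl (2S,4E)-2-[(4-methoxybenzyl)oxy]-2,4-dimethylicos-4-enoate | CCCCCCCCCCCCCCC/C=C(\C)C[C@](C)(OCc1ccc(OC)cc1)C(=O)O[Si](C)(C)C | intermediate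
11 | (2S,4E)-2-[(4-methoxybenzyl)oxy]-2,4-dimethylicos-4-enoic acid | CCCCCCCCCCCCCCC/C=C(\C)C[C@](C)(OCc1ccc(OC)cc1)C(O)=O | intermediate
12 | methyl (2S,4E)-2-[(4-methoxybenzyl)oxy]-2,4-dimethylicos-4-enoate | CCCCCCCCCCCCCCC/C=C(\C)C[C@](C)(OCc1ccc(OC)cc1)C(=O)OC | intermediate
13 | methyl (2S)-2-[(4-methoxybenzyl)oxy]-2-methyl-3-[(2R,3R)-2-methyl-3-pentadecyloxiran-2-yl]propanoate | CCCCCCCCCCCCCCC[C@H]1O[C@]1(C)C[C@](C)(OCc1ccc(OC)cc1)C(=O)OC | intermediate
14 | (2S)-2-[(4-methoxybenzyl)oxy]-2-methyl-3-[(2R,3R)-2-methyl-3-pentadecyloxiran-2-yl]propanal | CCCCCCCCCCCCCCC[C@H]1O[C@]1(C)C[C@](C)(OCc1ccc(OC)cc1)C=O | intermediate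
15 | (methoxymethyl)triphenylphosphonium chloride | COC[P+](c1ccccc1)(c1ccccc1)c1ccccc1.[Cl-] | starting material
16 | (2R,3R)-2-[(2S)-4-methoxy-2-[(4-methoxybenzyl)oxy]-2-methylbut-3-en-1-yl]-2-methyl-3-pentadecyloxirane (E/Z mixture) | CCCCCCCCCCCCCCC[C@H]1O[C@]1(C)C[C@](C)(OCc1ccc(OC)cc1)C=COC | intermediate
17 | (2S)-1-hydroperoxy-1-methoxy-2-[(4-methoxybenzyl)oxy]-2-methyl-3-[(2R,3R)-2-methyl-3-pentadecyloxiran-2-yl]propane (both C3 epimers) | CCCCCCCCCCCCCCC[C@H]1O[C@]1(C)C[C@](C)(OCc1ccc(OC)cc1)C(OC)OO | intermediate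
18 | (1R)-1-[(3S,5S,6RS)-6-methoxy-5-[(4-methoxybenzyl)oxy]-3,5-dimethyl-1,2-dioxan-3-yl]hexadecan-1-ol | CCCCCCCCCCCCCCC[C@@H](O)[C@]1(C)C[C@](C)(OCc2ccc(OC)cc2)C(OC)OO1 | intermediate
19 | O-{(1R)-1-[(3S,5S,6RS)-6-methoxy-5-[(4-methoxybenzyl)oxy]-3,5-dimethyl-1,2-dioxan-3-yl]hexadecyl} O-phenyl carbonothioate | CCCCCCCCCCCCCCC[C@@H](OC(=S)Oc1ccccc1)[C@]1(C)C[C@](C)(OCc2ccc(OC)cc2)C(OC)OO1 | intermediate
20 | (3R,5S,6RS)-3-hexadecyl-6-methoxy-5-[(4-methoxybenzyl)oxy]-3,5-dimethyl-1,2-dioxane | CCCCCCCCCCCCCCCC[C@]1(C)C[C@](C)(OCc2ccc(OC)cc2)C(OC)OO1 | intermediate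
21 | (4S,6R)-6-hexadecyl-3-methoxy-4,6-dimethyl-1,2-dioxan-4-ol | CCCCCCCCCCCCCCCC[C@]1(C)C[C@](C)(O)C(OC)OO1 | intermediate
22 | acetic anhydride | CC(=O)OC(C)=O | starting material
23 | (4S,6R)-6-hexadecyl-3-methoxy-4,6-dimethyl-1,2-dioxan-4-yl acetate | CCCCCCCCCCCCCCCC[C@]1(C)C[C@](C)(OC(C)=O)C(OC)OO1 | intermediate
24 | (4S,6R)-6-hexadecyl-3-methoxy-4,6-dimethyl-4-{[1-(trimethylsilyloxy)ethenyl]oxy}-1,2-dioxane | CCCCCCCCCCCCCCCC[C@]1(C)C[C@](C)(OC(=C)O[Si](C)(C)C)C(OC)OO1 | intermediate
25 | (3R,4aS,7aS)-3-hexadecyl-3,4a-dimethyl-4,4a,7,7a-tetrahydro-3H-furo[3,2-c][1,2]dioxin-6-one (C3 S, C4 S, C6 R in the route labels) | CCCCCCCCCCCCCCCC[C@]1(C)C[C@]2(C)OC(=O)C[C@@H]2OO1 | target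

Total step count: 16. Longest linear sequence: 15 steps (steps 1, 2 and 4–16 from hexadecanal; step 3 is a one-step side branch).

Steps most likely to fail

Step 16. The peroxyacetal may fragment under the amide base during enolisation, or the strained 5-(enolendo) closure may be slower than O-to-C silyl migration or heterolysis of the O–O bond. The fallback uses the known intermolecular reaction and sets out from 20. Me3SiOTf-mediated addition of 1-(tert-butyldimethylsilyloxy)-1-methoxyethene in CH2Cl2 at −78 °C to the peroxycarbenium ion would give methyl 2-[(3S,4S,6R)-6-hexadecyl-4-[(4-methoxybenzyl)oxy]-4,6-dimethyl-1,2-dioxan-3-yl]acetate F1. DDQ in buffered CH2Cl2 would then give methyl 2-[(3S,4S,6R)-6-hexadecyl-4-hydroxy-4,6-dimethyl-1,2-dioxan-3-yl]acetate F2, which lactonises with PPTS in CH2Cl2 and so returns to the route at 25. Facial selectivity at C3 then rests on the substrate, where attack anti to the C4 methyl is expected. Only the cis adduct can lactonise, and the trans epimer is removed at that stage.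

Step 11. The protonated epoxide may be opened by the wrong oxygen or suffer a hydride shift to the C7 ketone before the hydroperoxide arrives, or the hydroperoxy acetal may lose hydrogen peroxide under acid. The fallback gives up the epoxide and sets out from 12. Cobalt-catalysed hydroperoxysilylation (Mukaiyama–Isayama reaction; Co(acac)2, O2, Et3SiH, ClCH2CH2Cl, rt) places the peroxide on the tertiary alkene carbon and a hydrogen on C7, giving methyl (2S)-2-[(4-methoxybenzyl)oxy]-2,4-dimethyl-4-[(triethylsilyl)peroxy]icosanoate F3. Reduction with i-Bu2AlH at −78 °C gives (2S)-2-[(4-methoxybenzyl)oxy]-2,4-dimethyl-4-[(triethylsilyl)peroxy]icosanal F4. Camphorsulfonic acid in methanol then removes the silyl group and closes the cyclic methyl peroxyacetal, returning to the route at 20. The price is that the radical step forms C6 without stereocontrol, so 20 must be separated from its epimer at the hexadecyl-bearing carbon, (3S,5S)-3-hexadecyl-6-methoxy-5-[(4-methoxybenzyl)oxy]-3,5-dimethyl-1,2-dioxane F5.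

Step 13. The C7 radical may displace on O1 (epoxide formation with loss of the peroxide) before it is reduced, or stannyl radicals may attack the O–O bond. The fallback avoids radicals and sets out from 18. Dehydration with Ph2S[OC(CF3)2Ph]2 in CH2Cl2 at rt can only eliminate away from the quaternary C6 and would give (3S,5S)-3-(hexadec-1-en-1-yl)-6-methoxy-5-[(4-methoxybenzyl)oxy]-3,5-dimethyl-1,2-dioxane F6 as an E/Z mixture. Diimide reduction (KO2CN=NCO2K, AcOH, MeOH/CH2Cl2, 0 °C → rt), which spares peroxides, returns to the route at 20.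

Further compounds
F1 | step 16 | methyl 2-[(3S,4S,6R)-6-hexadecyl-4-[(4-methoxybenzyl)oxy]-4,6-dimethyl-1,2-dioxan-3-yl]acetate | CCCCCCCCCCCCCCCC[C@]1(C)C[C@](C)(OCc2ccc(OC)cc2)[C@H](CC(=O)OC)OO1
F2 | step 16 | methyl 2-[(3S,4S,6R)-6-hexadecyl-4-hydroxy-4,6-dimethyl-1,2-dioxan-3-yl]acetate | CCCCCCCCCCCCCCCC[C@]1(C)C[C@](C)(O)[C@H](CC(=O)OC)OO1
F3 | step 11 | methyl (2S)-2-[(4-methoxybenzyl)oxy]-2,4-dimethyl-4-[(triethylsilyl)peroxy]icosanoate (both C4 epimers) | CCCCCCCCCCCCCCCCC(C)(OO[Si](CC)(CC)CC)C[C@](C)(OCc1ccc(OC)cc1)C(=O)OC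
F4 | step 11 | (2S)-2-[(4-methoxybenzyl)oxy]-2,4-dimethyl-4-[(triethylsilyl)peroxy]icosanal (both C4 epimers) | CCCCCCCCCCCCCCCCC(C)(OO[Si](CC)(CC)CC)C[C@](C)(OCc1ccc(OC)cc1)C=O
F5 | step 11 | (3S,5S)-3-hexadecyl-6-methoxy-5-[(4-methoxybenzyl)oxy]-3,5-dimethyl-1,2-dioxane | CCCCCCCCCCCCCCCC[C@@]1(C)C[C@](C)(OCc2ccc(OC)cc2)C(OC)OO1
F6 | step 13 | (3S,5S)-3-(hexadec-1-en-1-yl)-6-methoxy-5-[(4-methoxybenzyl)oxy]-3,5-dimethyl-1,2-dioxane (E/Z mixture) | CCCCCCCCCCCCCCC=C[C@]1(C)C[C@](C)(OCc2ccc(OC)cc2)C(OC)OO1
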